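**Retrosynthetic overview**

1. Target 18 comes from its bis-silyl ether 17 by desilylation; the arene is bought and no ring is formed on the way. The chain is numbered C1′ (benzylic) to C17′.
2. Key cut: both Z-alkenes, C8′=C9′ and C14′=C15′, are disconnected together. Two Wittig reactions in one flask join ylide 14 (C15′–C17′), the C9′–C14′ core 6 and ylide 16 (arene plus C1′–C8′).
3. Feature used: O12′ is γ to C9′ but only β to C14′. In 6 only C9′ is masked as a five-membered lactol and C14′ stays a free aldehyde, so the two termini are told apart without protecting groups.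
4. Core 6 is the ozonolysis product of (1S)-cyclohex-3-en-1-ol 3: ring C3=C4 becomes C14′ and C9′, ring C1 becomes C12′. Alcohol 3 comes from a desymmetrising hydroboration of cyclohexa-1,4-diene 1, which sets the only stereocentre.
5. Ring events: the cyclohexene ring is cleaved in step 2, and the transient oxolane ring of 6 and 15 is opened in step 6.

Key step: step 6

Assumption: the sense of induction in step 1 is taken from the behaviour of this reagent with acyclic cis-alkenes; if the ring diene followed the opposite sense, the borane from (−)-α-pinene would be used with no other change.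

**Route**

Step 1
Reactants: 1 cyclohexa-1,4-diene
Product: 3 (1S)-cyclohex-3-en-1-ol, via cyclohexenyl diisopinocampheylborane 2 (not isolated)
Conditions: (−)-Ipc2BH [made in the flask from (+)-α-pinene and BH3·SMe2, THF, 0 °C], 1 (2 equiv), THF, −25 → 0 °C; then 3 M NaOH, 30% H2O2, 0 °C → rt
Reagents that add atoms: hydrogen peroxide, OO
Why: Asymmetric hydroboration of a cis-disubstituted ring alkene with the pinene-derived dialkylborane adds B–H syn to one of the enantiotopic faces of an alkene carbon under reagent control, and oxidation with retention should set C1 (the later C12′) as S; the four alkene carbons of 1 are equivalent and the excess of diene keeps the reaction at one alkene.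

Step 2
Reactants: 3 (1S)-cyclohex-3-en-1-ol
Product: 6 2-[(2S)-5-hydroxyoxolan-2-yl]acetaldehyde, via ozonide 4 (not isolated), via open hydroxy dialdehyde 5 (not isolated)
Conditions: O3/O2, CH2Cl2, −78 °C; N2 purge; PPh3 (1.05 equiv), −78 °C → rt; concentrate cold, take up in THF, use at once in step 6
Reagents that add atoms: ozone, [O-][O+]=O
Why: Criegee ozonolysis of the ring alkene and phosphine reduction of ozonide 4 give dialdehyde 5, in which O12′H closes on the γ-related C9′ to the five-membered lactol while the β-related C14′ aldehyde stays free; C12′ is not touched and the medium is neutral.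

Step 3
Reactants: 7 5-bromobenzene-1,3-diol
Product: 8 1-bromo-3,5-bis(tert-butyldimethylsilyloxy)benzene
Conditions: TBSCl (2.3 equiv), imidazole, DMF, rt
Reagents that add atoms: tert-butyldimethylsilyl chloride, CC(C)(C)[Si](C)(C)Cl
Why: Imidazole-promoted O-silylation masks both acidic phenols for the Grignard and ylide chemistry and can be removed at the end under conditions that spare the alkenes.

Step 4
Reactants: 8 1-bromo-3,5-bis(tert-butyldimethylsilyloxy)benzene, 9 1,8-dibromooctane
Product: 11 1-(8-bromooctyl)-3,5-bis(tert-butyldimethylsilyloxy)benzene, via aryl Grignard reagent 10 (not isolated)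
Conditions: Mg, THF, 40 °C; then add to 9 (3 equiv), Li2CuCl4 (3 mol %), THF, −10 °C → rt
Reagents that add atoms: none
Why: Magnesium insertion and copper-catalysed Grignard cross-coupling with a primary alkyl bromide (Kochi type) form the aryl–C1′ bond; the excess of the symmetrical dibromide keeps the reaction at mono-substitution and the aryl silyl ethers are inert to both reagents.

Step 5
Reactants: 11 1-(8-bromooctyl)-3,5-bis(tert-butyldimethylsilyloxy)benzene
Product: 12 {8-[3,5-bis(tert-butyldimethylsilyloxy)phenyl]octyl}triphenylphosphonium bromide
Conditions: PPh3 (1.2 equiv), MeCN, reflux; dry by azeotrope with toluene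
Reagents that add atoms: triphenylphosphine, c1ccc(cc1)P(c1ccccc1)c1ccccc1
Why: SN2 quaternisation of triphenylphosphine by the primary bromide under neutral conditions gives the phosphonium salt that carries the arene and C1′–C8′.

Step 6
Reactants: 6 2-[(2S)-5-hydroxyoxolan-2-yl]acetaldehyde, 13 propyltriphenylphosphonium bromide, 12 {8-[3,5-bis(tert-butyldimethylsilyloxy)phenyl]octyl}triphenylphosphonium bromide
Product: 17 5-[(8Z,12S,14Z)-12-hydroxyheptadeca-8,14-dien-1-yl]-1,3-bis(tert-butyldimethylsilyloxy)benzene, via propylidene ylide 14 (not isolated), via pentenyl lactol 15 (not isolated), via aryloctylidene ylide 16 (not isolated)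
Conditions: 13 (1.0 equiv), NaHMDS (0.98 equiv), THF, 0 °C; add dropwise to 6, THF, −78 °C, then −20 °C; then 12 (2.3 equiv) premixed with NaHMDS (2.2 equiv) in THF at 0 °C, add, −20 °C → rt; aq NH4Cl
Reagents that add atoms: none
Why: Two Wittig olefinations in one flask join three components: ylide 14 adds at −78 °C to the only free carbonyl of 6 (C14′) through the kinetically favoured cis-oxaphosphetane, which collapses to the Z-alkene and leaves γ-lactol 15, and on warming with excess ylide 16 this lactol opens to its γ-hydroxy aldehyde and is olefinated at C9′ in the same way. The closest known reaction types are the Z-selective Wittig reaction of non-stabilised ylides with aliphatic aldehydes under lithium-free conditions and the Wittig opening of γ-lactols to cis-alkenols used in prostanoid chemistry. No ring is closed; the oxolane ring of 6 is opened and O12′ is released as the free secondary alcohol. No stereocentre is created: C12′ comes unchanged from 3 and carries no acidic hydrogen, and the Z geometry of both C14′=C15′ and C8′=C9′ is set by the kinetic [2+2] addition of the non-stabilised ylides with a sodium base at low temperature. The step needs chemoselectivity between the two termini, which the substrate provides because O12′ can mask C9′ as a five-membered hemiacetal but cannot mask C14′ (a four-membered ring would be needed), and because the lactol terminus can react only after ring opening, which should be slow at −78 °C; dosing 14 at one equivalent and adding 16 only afterwards keeps each ylide at its own terminus. The low temperature and the speed of the first olefination are also meant to outrun β-elimination of O12′ from the β-alkoxy aldehyde.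

Step 7
Reactants: 17 5-[(8Z,12S,14Z)-12-hydroxyheptadeca-8,14-dien-1-yl]-1,3-bis(tert-butyldimethylsilyloxy)benzene
Product: 18 5-[(8Z,12S,14Z)-12-hydroxyheptadeca-8,14-dien-1-yl]benzene-1,3-diol
Conditions: TBAF (2.5 equiv), AcOH (2.5 equiv), THF, 0 °C
Reagents that add atoms: none
Why: Fluoride cleaves the aryl silyl ethers (and any silyl group that may have migrated to O12′ in step 6) through pentacoordinate silicon, and the acetic acid buffer keeps the medium near neutral so that the Z-alkenes, the homoallylic alcohol and the resorcinol stay intact.

**Compound list**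

1 | cyclohexa-1,4-diene | C1=CCC=CC1 | starting material
2 | [(1S)-cyclohex-3-en-1-yl]di(isopinocampheyl)borane (Ipc groups from (+)-α-pinene) | C[C@@H]1[C@H]2C[C@H](C2(C)C)C[C@H]1B([C@@H]1CC=CCC1)[C@@H]1C[C@@H]2C[C@H]([C@H]1C)C2(C)C | intermediate
3 | (1S)-cyclohex-3-en-1-ol | O[C@@H]1CC=CCC1 | intermediate
4 | (3S)-7,8,9-trioxabicyclo[4.2.1]nonan-3-ol (ozonide, both bridgehead arrangements) | O[C@@H]1CC2OOC(CC1)O2 | intermediate
5 | (3S)-3-hydroxyhexanedial | O=CC[C@@H](O)CCC=O | intermediate
6 | 2-[(2S)-5-hydroxyoxolan-2-yl]acetaldehyde (both anomers) | O=CC[C@@H]1CCC(O)O1 | intermediate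
7 | 5-bromobenzene-1,3-diol | Oc1cc(O)cc(Br)c1 | starting material
8 | 1-bromo-3,5-bis(tert-butyldimethylsilyloxy)benzene | CC(C)(C)[Si](C)(C)Oc1cc(Br)cc(O[Si](C)(C)C(C)(C)C)c1 | intermediate
9 | 1,8-dibromooctane | BrCCCCCCCCBr | starting material
10 | [3,5-bis(tert-butyldimethylsilyloxy)phenyl]magnesium bromide | CC(C)(C)[Si](C)(C)Oc1cc([Mg]Br)cc(O[Si](C)(C)C(C)(C)C)c1 | intermediate
11 | 1-(8-bromooctyl)-3,5-bis(tert-butyldimethylsilyloxy)benzene | CC(C)(C)[Si](C)(C)Oc1cc(CCCCCCCCBr)cc(O[Si](C)(C)C(C)(C)C)c1 | intermediate
12 | {8-[3,5-bis(tert-butyldimethylsilyloxy)phenyl]octyl}triphenylphosphonium bromide | CC(C)(C)[Si](C)(C)Oc1cc(CCCCCCCC[P+](c2ccccc2)(c2ccccc2)c2ccccc2)cc(O[Si](C)(C)C(C)(C)C)c1.[Br-] | intermediate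
13 | propyltriphenylphosphonium bromide | CCC[P+](c1ccccc1)(c1ccccc1)c1ccccc1.[Br-] | starting material
14 | propylidene(triphenyl)phosphorane | CCC=P(c1ccccc1)(c1ccccc1)c1ccccc1 | intermediate
15 | (5S)-5-[(2Z)-pent-2-en-1-yl]oxolan-2-ol (both anomers) | CC/C=C\C[C@@H]1CCC(O)O1 | intermediate
16 | {8-[3,5-bis(tert-butyldimethylsilyloxy)phenyl]octylidene}(triphenyl)phosphorane | CC(C)(C)[Si](C)(C)Oc1cc(CCCCCCCC=P(c2ccccc2)(c2ccccc2)c2ccccc2)cc(O[Si](C)(C)C(C)(C)C)c1 | intermediate
17 | 5-[(8Z,12S,14Z)-12-hydroxyheptadeca-8,14-dien-1-yl]-1,3-bis(tert-butyldimethylsilyloxy)benzene | CC/C=C\C[C@@H](O)CC/C=C\CCCCCCCc1cc(O[Si](C)(C)C(C)(C)C)cc(O[Si](C)(C)C(C)(C)C)c1 | intermediate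
18 | 5-[(8Z,12S,14Z)-12-hydroxyheptadeca-8,14-dien-1-yl]benzene-1,3-diol | CC/C=C\C[C@@H](O)CC/C=C\CCCCCCCc1cc(O)cc(O)c1 | target

**Step count**

Total step count: 7.
Longest linear sequence: 5 steps (steps 3, 4, 5, 6, 7); the core branch is steps 1, 2, 6, 7.

**Steps most likely to fail**

Step 6. The chemoselection between the two carbonyl termini may be incomplete. The hydroxyl of the lactol can transfer its proton to the first ylide, and the lactolate then opens and exposes C9′. The lactol hydroxyl can also add to the C14′ aldehyde and mask it as a bicyclic hemiacetal. Base-induced β-elimination of O12′ before olefination would in addition erode the configuration at C12′. The fallback tells the termini apart by oxidation level instead of by rate; it sets out from 3 and comes back at 15. Alcohol 3 is ozonised as in step 2 but worked up oxidatively (H2O2, HCO2H), so that both termini become carboxyl groups and the hydroxy diacid can lactonise only at C9′, giving 2-[(2S)-5-oxooxolan-2-yl]acetic acid F1. Borane–dimethyl sulfide (THF, 0 °C) reduces the free acid beside the lactone to (5S)-5-(2-hydroxyethyl)oxolan-2-one F2. Dess–Martin oxidation gives 2-[(2S)-5-oxooxolan-2-yl]acetaldehyde F3. Ylide 14 (THF, −78 °C) olefinates this aldehyde beside the inert lactone to (5S)-5-[(2Z)-pent-2-en-1-yl]oxolan-2-one F4. DIBAL-H (CH2Cl2, −78 °C) then gives 15, now isolated, which is treated with ylide 16 as in the second half of step 6 to reach 17.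

Step 2. The small, polar hydroxy dialdehyde may be lost by self-condensation or dehydration during concentration, and peroxidic material may be carried into the ylide step. The fallback replaces ozonolysis by glycol cleavage; it sets out from 3 and comes back at 6. Dihydroxylation (OsO4 cat., NMO, acetone/water) should give the storable (1S,2R,4S)-cyclohexane-1,2,4-triol F5, together with its 1R,2S,4S diastereomer, which leads to the same product. Cleavage with NaIO4 on silica gel in CH2Cl2 at rt, filtration and drying over molecular sieves would give a peroxide-free solution of 6 that goes into step 6 without concentration.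

Step 1. Discrimination of the enantiotopic faces of each alkene carbon may be poor, because a ring alkene reacts slowly with the hindered borane and pinene can then leave the reagent; some double hydroboration may also occur. The fallback sets the stereocentre by catalytic desymmetrisation of a meso epoxide; it sets out from 1 and comes back at 3. Mono-epoxidation (mCPBA, 0.5 equiv, CH2Cl2, NaHCO3, 0 °C) gives meso cis-7-oxabicyclo[4.1.0]hept-3-ene F6. Enantioselective anti ring opening with benzeneselenol under a chiral salen-type Lewis acid catalyst, with the catalyst enantiomer chosen accordingly, should give (1R,6R)-6-(phenylselanyl)cyclohex-3-en-1-ol F7. Radical deselenation (Bu3SnH, AIBN, benzene, 80 °C) then gives 3; the descriptor at C1 changes from R to S only because the selenium-bearing neighbour loses its priority.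

**Further compounds**

F1 | step 6 | 2-[(2S)-5-oxooxolan-2-yl]acetic acid | OC(=O)C[C@@H]1CCC(=O)O1
F2 | step 6 | (5S)-5-(2-hydroxyethyl)oxolan-2-one | OCC[C@@H]1CCC(=O)O1
F3 | step 6 | 2-[(2S)-5-oxooxolan-2-yl]acetaldehyde | O=CC[C@@H]1CCC(=O)O1
F4 | step 6 | (5S)-5-[(2Z)-pent-2-en-1-yl]oxolan-2-one | CC/C=C\C[C@@H]1CCC(=O)O1
F5 | step 2 | (1S,2R,4S)-cyclohexane-1,2,4-triol (with its 1R,2S,4S diastereomer) | O[C@@H]1C[C@@H](O)[C@@H](O)CC1
F6 | step 1 | cis-7-oxabicyclo[4.1.0]hept-3-ene (meso) | C1=CC[C@H]2O[C@H]2C1
F7 | step 1 | (1R,6R)-6-(phenylselanyl)cyclohex-3-en-1-ol | O[C@@H]1CC=CC[C@H]1[Se]c1ccccc1
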